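In this flask D takes up X on the road to D.X 3.07 times as fast as on the road to Z, and the bench rule of thumb says that a product mix follows such speeds.

D 0.0050 M; X 5.00 mM (in portions, 3); L 100 µM; time 10 min; the portions of X follow each other after 0.15 s, the first at the start

    D + X ⇌ Z (K1 = 486 /M, k1 = 1580 /M/s)
    L + L ⇌ L2 (K2 = 3250 /M, k2 = 3900 /M/s)
    D.X + L ⇌ Z + L, rate k3*[L]*[D.X] forward; the back reaction follows from the equilibrium constant (k3 = 13700 /M/s)
    D + X ⇌ D.X (K4 = 766 /M, k4 = 4850 /M/s)
    D ⇌ G (K5 = 0.825, k5 = 0.201 /s)

- where a step has two of a species, its rate is k times that concentration squared, and two are used at each turn
- what has gone from D into another species counts as reacted, even if it can come back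
- the reaction counts as stopped when no species that holds the D changes by six tenths of a point or more over the second half of the time
- run time (flask): 10 min

- why nothing more happens at 10 min, or that something still does (no working catalyst is left / forward and back rates have come level / all of D has reacted / it is still moving / X has run out first)
- part of the D gone at 10 min
- the D.X standing at 10 min, as a percentage of the D charged

Applied honestly, the rule gives me 3.07 parts of D.X to one of Z, which is kinetic control. But the rule stands as long as D.X and Z do not trade, and they have two ways of trading: L, the catalyst, carries each into the other, and both additions run back, D.X to D and X at 6.33 /s and Z at 3.25 /s. The level at which that trade balances is what I carry: the split, 1.58, the equilibrium constant of the D.X road over that of the Z road, which is the ratio [D.X]/[Z] at which the exchange stands still.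

With [L] and the sum of D.X and Z held, the exchange through L is first order in the distance from that level. Integrating gives an exponential whose rate constant is 13700 /M/s times [L] times one plus the split. With the whole charge of L free, this makes a half-life of 0.196 s. Some L pairs with itself, so the true figure is longer. Z, which falls back more slowly than D.X, has a half-life of 0.213 s by that back step. The border of the rule is the ratio of time to such half-lives, and the run of 10 min is 2817 of this one and 3061 of the one through L. So at the end of this flask I expect a ratio of 1.58, not 3.07, and I commit to that ratio and to no amounts.

The forecast goes further. It holds that “the mixture reaches true equilibrium within about a minute”, and it gives: forward and back rates have come level, with 77.3 % of D gone and 35.9 % of the D charged standing as D.X.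

The simulated flask gives the same: forward and back rates have come level, 77.3 % gone and 35.9 % as D.X. By the step through L taken by itself, D.X and Z relax with a half-life of 0.285 s, with 69.0 % of the catalyst as L, and the slowest mode of the whole flask has a half-life of 2.04 s, both far below the 10 min of the run, and D.X already stands at 35.9 % and Z at 22.8 % after 5.00 min. The ratio in this flask reads 1.58, and the neighbour flask charged with 0.0085 M of D, holding D.X at 27.5 % and Z at 17.4 % of its own D, reads 1.58.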